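(The data stem from a simulated flask on assumed constants, noise included.)

In a one-step world, where open intermediate and second intermediate combine to target and nothing comes back, you need one constant, and Friday's run should supply it.

the same everywhere: substrate 0.10 M
- Saturday's: partner 0.10 M; temperature 65 °C; run made earlier
- Friday's: partner 0.22 M; temperature 76 °C; run made earlier
- autumn: partner 0.150 M; temperature 60 °C; time 25 min
- spring: partner 0.150 M; temperature 80 °C; time 25 min

| run | time / min | target / % | side product / % | substrate / % | open intermediate / % |
|---|---|---|---|---|---|
| Saturday's | 3.00 | 2.4 | 1.1 | 4.8 | 93.4 |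
| Saturday's | 8.00 | 9.5 | 0 | 1.0 | 91.9 |
| Saturday's | 15.0 | 19.5 | 0 | 1.3 | 78.2 |
| Saturday's | 25.0 | 34.6 | 0 | 1.0 | 66.7 |
| Friday's | 2.50 | 10.5 | 0 | 0.4 | 90.4 |
| Friday's | 5.00 | 26.9 | 0.2 | 0 | 72.1 |
| Friday's | 10.0 | 52.8 | 0.1 | 0 | 47.5 |
| Friday's | 12.0 | 57.6 | 0 | 0 | 40.3 |

(readings scatter by 1 percentage point)

- percentages count the substrate that a species holds: one side product counts as two
- on the list of suspects stand: substrate -> open intermediate; partner -> second intermediate; open intermediate + second intermediate <-> target; substrate + target -> side product

- which of these there is most of at the end, counted by the substrate in it, autumn (target / open intermediate / substrate / side product)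
- which of these there is most of at the end, counted by the substrate in it, spring (target / open intermediate / substrate / side product)
- final amount of the leader among these, as a percentage of the substrate charged, in autumn
- final amount of the leader among these, as a percentage of the substrate charged, in spring

Take the two last gaps of Friday's run and use mean values in each, counting all partner as already converted, so that [second intermediate] is the partner charge less [target]:

first gap: rate 0.00518 M min⁻¹, [open intermediate] 0.0598 M, [target] 0.0399 M, [second intermediate] 0.180 M

second gap: rate 0.00240 M min⁻¹, [open intermediate] 0.0439 M, [target] 0.0552 M, [second intermediate] 0.165 M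

The first gap alone gives a constant of 0.481 L mol⁻¹ min⁻¹, which promises 0.00348 M min⁻¹ in the second gap, more than the reading there. That single constant is the weak link, so I reforge it by letting each gap be forward minus backward, and the two equations give

forward 0.621 L mol⁻¹ min⁻¹, the ratio of forward to backward K = 16.4 L mol⁻¹, and so backward 0.0379 min⁻¹

K, the balance ratio [target]/([open intermediate][second intermediate]), is a reading that rests on a two-minute gap, so you should hold it loosely. I carry it unchanged from Friday's temperature to spring, where at balance the target share is K[second intermediate] / (one + K[second intermediate]). Start with all substrate as target, then put each answer back in: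

[second intermediate] 0.0500 M gives 45.0%

0.105 M gives 63.2%

0.0868 M gives 58.7%

0.0913 M gives 59.9%

The approach to balance takes about 8.42 min, shorter than the 25 min allowed, so I commit to target leading spring at 59.9%. Autumn I place by Saturday's last reading, open intermediate leading near 66.7%.

The forecast says open intermediate at 62% in autumn and target at 75% in spring, noting “Possible reversibility pulls this down”, and its spring figure is higher than my 59.9%.

The flask gives open intermediate at 66.0% in autumn and target at 57.3% in spring.

    substrate → open intermediate (k = 0.624 min⁻¹, Ea = 89.0 kJ mol⁻¹)
    partner → second intermediate (k = 0.0687 min⁻¹, Ea = 95.0 kJ mol⁻¹)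
    open intermediate + second intermediate ⇌ target (K = 27.9 L mol⁻¹, k = 0.298 L mol⁻¹ min⁻¹, Ea = 54.0 kJ mol⁻¹, ΔH = −30.0 kJ mol⁻¹)
    substrate + target → side product (k = 0.395 L mol⁻¹ min⁻¹, Ea = 62.0 kJ mol⁻¹)
    (constants at 60 °C)

The ratio K stands at 14.5 L mol⁻¹ at the end of spring. The backward run from target is a part of why spring stops where it does: the same spring flask without that step reaches 84.2% target instead of 57.3%. Autumn has the same charges, so my 16.4 L mol⁻¹ gives the same 59.9% there, but the difference in temperature is the main reason for the gap in target between the two flasks at 25 min: spring held at autumn's temperature gives 34.0% target, and autumn at 250 min holds 69.2% target with its ratio at 27.9 L mol⁻¹.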